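**Plan**

1. Numbering (germacrane): C1 ketone, C2=C3 and the C3–O–C10 oxygen form furanone ring A; C4=C5 (C15 on C4), C6–C9 and that oxygen complete the nine-membered ring B; O6–C12(=O)–C11(=C13)–C7 is lactone ring C; C14 is the methyl on C10.
2. Retrosynthetic cuts, in order: C8 O–acyl and C15 O–Si; C11=C13 and C7–C11 in one operation (ring C, from a C6 phosphonoacetate and a trans C7–C8 epoxide); C4=C5 (ring B, ring-closing metathesis); O6–C12; the epoxide oxygen; C5–C6; C7=C8 (cross-metathesis); O–C3 (ring A); C1–C2; C9–C10.
3. Forward: the lactate-derived C10 unit and a C2–C4/C15 enyne are joined at C1–C2, ring A is closed, the C9–C5 chain is grown from the allyl group, then ring B and finally ring C are closed.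
4. Feature used by the key step: on ring C the C7–C11 bond is anti to the C8–O bond and trans to C6–O, and O6 sits on the carbon next to C7, so a carbanion held on O6 can reach the rear of C7 of a trans C7–C8 epoxide through a five-membered ring.
5. Stereochemistry: C10 from (S)-lactic acid (alkylation of its pivalaldehyde acetal with self-regeneration of the centre); C6 from ligand-controlled vinyl addition; C7 and C8 from an E alkene and Sharpless epoxidation, both made on the open chain where geometry and face can be controlled; C7 is inverted and C8 kept in the key step; the 4Z alkene is enforced by ring B.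

Key step: step 14

Remark: Zn(CH=CH2)2 is assumed to be at hand as a stock solution made beforehand from CH2=CHMgBr and ZnCl2.

**Route**

Step 1
Reactants: 1 (S)-lactic acid
Product: 2 (2S,5S)-2-tert-butyl-5-methyl-1,3-dioxolan-4-one (cis acetal)
Conditions: pivalaldehyde, TsOH·H2O (cat.), pentane, reflux, Dean–Stark trap; crystallisation at −78 °C
Reagents that add atoms: pivalaldehyde CC(C)(C)C=O
Why: Acid-catalysed acetalisation to the 1,3-dioxolan-4-one with azeotropic removal of water should favour the cis acetal, whose new acetal centre (2S) is set under thermodynamic control by the lactate centre, and the cis isomer can be purified by crystallisation.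

Step 2
Reactants: 2 (2S,5S)-2-tert-butyl-5-methyl-1,3-dioxolan-4-one, 3 allyl bromide
Product: 4 (2S,5R)-2-tert-butyl-5-methyl-5-(prop-2-en-1-yl)-1,3-dioxolan-4-one
Conditions: LiN(iPr)2, THF, −78 °C; then 3, −78 → −20 °C
Reagents that add atoms: none
Why: Enolate alkylation with self-regeneration of the stereocentre, in which the planar lithium enolate keeps only the acetal centre and allyl bromide should enter anti to the tert-butyl group, so the future C10 is formed as the R quaternary centre with net retention.

Step 3
Reactants: 4 (2S,5R)-2-tert-butyl-5-methyl-5-(prop-2-en-1-yl)-1,3-dioxolan-4-one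
Product: 5 (2R)-2-hydroxy-N-methoxy-N,2-dimethylpent-4-enamide
Conditions: MeNHOMe·HCl, iPrMgCl, THF, −20 → 0 °C; aq NH4Cl
Reagents that add atoms: N,O-dimethylhydroxylamine hydrochloride CNOC.Cl
Why: Weinreb amide formation by aminolysis of the acylal-type lactone with the chloromagnesium amide, after which the released hemiacetal collapses to pivalaldehyde and leaves the tertiary alcohol free without touching the quaternary centre.

Step 4
Reactants: 6 2-bromoprop-2-en-1-ol
Product: 7 (2-bromoprop-2-en-1-yloxy)(tert-butyl)dimethylsilane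
Conditions: TBSCl, imidazole, CH2Cl2, 0 °C → rt
Reagents that add atoms: tert-butyldimethylsilyl chloride CC(C)(C)[Si](C)(C)Cl
Why: Imidazole-promoted silyl ether formation on a primary allylic alcohol is routine and gives the C15 protecting group that is carried to the last step.

Step 5
Reactants: 7 (2-bromoprop-2-en-1-yloxy)(tert-butyl)dimethylsilane, 8 ethynyltrimethylsilane
Product: 9 tert-butyldimethyl[2-methylidene-4-(trimethylsilyl)but-3-yn-1-yloxy]silane
Conditions: Pd(PPh3)2Cl2 (cat.), CuI (cat.), iPr2NH, THF, 45 °C
Reagents that add atoms: none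
Why: Sonogashira coupling, in which zerovalent palladium inserts into the vinyl C–Br bond and the copper acetylide transmetalates, should give the cross-conjugated enyne (C2–C3–C4 with C15) without affecting the silyl ether.

Step 6
Reactants: 9 tert-butyldimethyl[2-methylidene-4-(trimethylsilyl)but-3-yn-1-yloxy]silane
Product: 10 tert-butyldimethyl(2-methylidenebut-3-yn-1-yloxy)silane
Conditions: K2CO3 (cat.), MeOH, 0 °C
Reagents that add atoms: none
Why: Carbonate-catalysed methanolysis of the alkynyl C–Si bond (protodesilylation) is much faster than cleavage of the alkyl silyl ether, so only the alkyne terminus is freed.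

Step 7
Reactants: 5 (2R)-2-hydroxy-N-methoxy-N,2-dimethylpent-4-enamide, 10 tert-butyldimethyl(2-methylidenebut-3-yn-1-yloxy)silane
Product: 11 (4R)-8-[(tert-butyldimethylsilyloxy)methyl]-4-hydroxy-4-methylnona-1,8-dien-6-yn-5-one
Conditions: 10 (2.3 equiv), nBuLi (2.2 equiv), THF, −78 °C; then 5, −78 → −20 °C; aq NH4Cl
Reagents that add atoms: none
Why: Acyl substitution of a Weinreb amide by a lithium acetylide, in which the first equivalent deprotonates the tertiary hydroxyl and the second adds to give a chelated tetrahedral intermediate that releases the ynone only on work-up, so the C1–C2 bond forms without over-addition.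

Step 8
Reactants: 11 (4R)-8-[(tert-butyldimethylsilyloxy)methyl]-4-hydroxy-4-methylnona-1,8-dien-6-yn-5-one
Product: 12 (2R)-5-[3-(tert-butyldimethylsilyloxy)prop-1-en-2-yl]-2-methyl-2-(prop-2-en-1-yl)furan-3(2H)-one
Conditions: (4-CF3C6H4)3PAuCl (cat.), AgOTf (cat.), toluene, rt
Reagents that add atoms: none
Why: Cycloisomerisation of a hydroxy alkynone to a 3(2H)-furanone, in which cationic monovalent gold activates the alkyne and the tertiary hydroxyl adds to C3 in a 5-endo-dig closure, forms ring A and ties up the C10 oxygen while C10 itself is untouched.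

Step 9
Reactants: 12 (2R)-5-[3-(tert-butyldimethylsilyloxy)prop-1-en-2-yl]-2-methyl-2-(prop-2-en-1-yl)furan-3(2H)-one, 13 (E)-but-2-enal
Product: 14 (2E)-4-{(2R)-5-[3-(tert-butyldimethylsilyloxy)prop-1-en-2-yl]-2-methyl-3-oxo-2,3-dihydrofuran-2-yl}but-2-enal
Conditions: 13 (excess), second-generation Hoveyda–Grubbs catalyst (cat.), CH2Cl2, 40 °C
Reagents that add atoms: none
Why: Olefin cross-metathesis of the terminal allyl alkene with an enal should give the E C7=C8 enal, while the hindered, electron-poor 1,1-disubstituted C4 alkene stays out of the reaction and cannot close a ring with the allyl group without a bridgehead alkene.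

Step 10
Reactants: 14 (2E)-4-{(2R)-5-[3-(tert-butyldimethylsilyloxy)prop-1-en-2-yl]-2-methyl-3-oxo-2,3-dihydrofuran-2-yl}but-2-enal
Product: 15 (2R)-5-[3-(tert-butyldimethylsilyloxy)prop-1-en-2-yl]-2-[(2E,4R)-4-hydroxyhexa-2,5-dien-1-yl]-2-methylfuran-3(2H)-one
Conditions: Zn(CH=CH2)2, (+)-DAIB [(+)-3-exo-(dimethylamino)isoborneol] (cat.), toluene, −20 → 0 °C; aq NH4Cl
Reagents that add atoms: divinylzinc C=C[Zn]C=C
Why: Amino-alcohol-catalysed 1,2-addition of an organozinc reagent to an aldehyde, in which the (+)-ligand should direct the vinyl group to the Re face of the C6 aldehyde and so set C6 as R, while the vinylogous ester of ring A does not react with organozincs.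

Step 11
Reactants: 15 (2R)-5-[3-(tert-butyldimethylsilyloxy)prop-1-en-2-yl]-2-[(2E,4R)-4-hydroxyhexa-2,5-dien-1-yl]-2-methylfuran-3(2H)-one
Product: 16 (2R)-5-[3-(tert-butyldimethylsilyloxy)prop-1-en-2-yl]-2-({(2R,3R)-3-[(1R)-1-hydroxyprop-2-en-1-yl]oxiran-2-yl}methyl)-2-methylfuran-3(2H)-one
Conditions: Ti(OiPr)4 (cat.), D-(−)-diisopropyl tartrate (cat.), tBuOOH, 4 Å molecular sieves, CH2Cl2, −20 °C
Reagents that add atoms: tert-butyl hydroperoxide CC(C)(C)OO
Why: Sharpless asymmetric epoxidation of a secondary E-allylic alcohol, in which the (6R) carbinol is the fast-reacting isomer with the D-(−)-tartrate and oxygen should be delivered to the C7=C8 face that gives the erythro trans epoxide (7R,8R as named here), while the C6 vinyl group and any (6S) epimer react slowly and the electron-poor ring A and C4 alkene not at all, so the step sets C7 and C8 and also raises the purity at C6.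

Step 12
Reactants: 16 (2R)-5-[3-(tert-butyldimethylsilyloxy)prop-1-en-2-yl]-2-({(2R,3R)-3-[(1R)-1-hydroxyprop-2-en-1-yl]oxiran-2-yl}methyl)-2-methylfuran-3(2H)-one, 17 (diethoxyphosphoryl)acetic acid
Product: 18 (1R)-1-[(2S,3R)-3-({(2R)-5-[3-(tert-butyldimethylsilyloxy)prop-1-en-2-yl]-2-methyl-3-oxo-2,3-dihydrofuran-2-yl}methyl)oxiran-2-yl]prop-2-en-1-yl (diethoxyphosphoryl)acetate
Conditions: 17, DCC, DMAP (cat.), CH2Cl2, 0 °C → rt
Reagents that add atoms: none
Why: Steglich (carbodiimide) esterification of the secondary C6 hydroxyl under neutral conditions should leave the neighbouring epoxide intact, and the C7 descriptor changes from R to S only through the priority rules.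

Step 13
Reactants: 18 (1R)-1-[(2S,3R)-3-({(2R)-5-[3-(tert-butyldimethylsilyloxy)prop-1-en-2-yl]-2-methyl-3-oxo-2,3-dihydrofuran-2-yl}methyl)oxiran-2-yl]prop-2-en-1-yl (diethoxyphosphoryl)acetate
Product: 19 (4Z,6R,7S,8R,10R)-15-(tert-butyldimethylsilyloxy)-3,10:7,8-diepoxy-1-oxo-11,12,13-trinorgermacra-2,4-dien-6-yl (diethoxyphosphoryl)acetate (macrocyclic trans C7–C8 epoxide with the C6 phosphonoacetate)
Conditions: second-generation Grubbs catalyst (cat.), toluene (high dilution), 80 °C
Reagents that add atoms: none
Why: Ring-closing metathesis, in which the ruthenium carbene should load on the monosubstituted C5 vinyl group and close onto the 1,1-disubstituted C4 alkene with loss of ethene, forms ring B, whose nine members can hold the new trisubstituted alkene only with C3 and C6 cis (4Z), the E geometry needed for the trans epoxide having been fixed beforehand on the open chain.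

Step 14
Reactants: 19 (4Z,6R,7S,8R,10R)-15-(tert-butyldimethylsilyloxy)-3,10:7,8-diepoxy-1-oxo-11,12,13-trinorgermacra-2,4-dien-6-yl (diethoxyphosphoryl)acetate
Product: 21 (4Z,6R,7R,8R,10R)-15-(tert-butyldimethylsilyloxy)-3,10-epoxy-8-hydroxy-1-oxogermacra-2,4,11(13)-trien-12,6-olide, via phosphono lactone 20 (not isolated)
Conditions: LiN(SiMe3)2 (1.05 equiv), LiClO4, THF, −20 °C → rt; then (CH2O)n, 0 °C → rt; pH 7 phosphate buffer
Reagents that add atoms: formaldehyde (as paraformaldehyde) C=O
Why: LiN(SiMe3)2 removes the proton between the phosphoryl and carbonyl groups and the stabilised carbanion at C11 attacks C7 from the side opposite the epoxide oxygen (intramolecular SN2), which closes ring C and frees the C8 alkoxide; this alkoxide is at once protonated by the much more acidic C11–H of phosphono lactone 20, and the resulting phosphonate enolate condenses with formaldehyde and expels diethyl phosphate (Horner–Wadsworth–Emmons olefination) to form C11=C13. The closest known reaction types are the alkylation of epoxides by phosphonoacetate anions with subsequent formaldehyde olefination, the base-induced closure of carbamates of 2,3-epoxy alcohols onto C2, and the tandem conjugate addition–olefination of alcohol-tethered phosphonoacetates. Ring C closes in the 5-exo-tet mode. C7 is the only new stereocentre and is set by inversion at the (7S,8R) trans epoxide, so C11 ends up anti to the C8 oxygen and trans to O6 (7R), while C6 and C8 keep their configurations. The step needs attack at C7 and not at C8, which the three-atom O6–C12–C11 tether secures because reaching the rear of C8 would require a six-membered ring that spans the epoxide, and coordination of the epoxide by LiClO4 assists the opening. It also needs the lactone to stay on O6: ring C is masked as its enolate until the olefination, only one equivalent of base is used and the mixture is quenched at pH 7, so the C8 hydroxyl has little opportunity to transacylate.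

Step 15
Reactants: 21 (4Z,6R,7R,8R,10R)-15-(tert-butyldimethylsilyloxy)-3,10-epoxy-8-hydroxy-1-oxogermacra-2,4,11(13)-trien-12,6-olide
Product: 22 (4Z,6R,7R,8R,10R)-15-(tert-butyldimethylsilyloxy)-3,10-epoxy-8-(2-methylpropanoyloxy)-1-oxogermacra-2,4,11(13)-trien-12,6-olide
Conditions: (iPrCO)2O, DMAP (cat.), Et3N, CH2Cl2, 0 °C
Reagents that add atoms: isobutyric anhydride CC(C)C(=O)OC(=O)C(C)C
Why: DMAP-catalysed acyl transfer to the C8 hydroxyl, the only free hydroxyl, proceeds with retention at C8 and, run cold and briefly, should outpace lactone migration and conjugate addition to the methylene lactone.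

Step 16
Reactants: 22 (4Z,6R,7R,8R,10R)-15-(tert-butyldimethylsilyloxy)-3,10-epoxy-8-(2-methylpropanoyloxy)-1-oxogermacra-2,4,11(13)-trien-12,6-olide
Product: 23 (4Z,6R,7R,8R,10R)-3,10-epoxy-15-hydroxy-8-(2-methylpropanoyloxy)-1-oxogermacra-2,4,11(13)-trien-12,6-olide (CNP0176924.3)
Conditions: HF·pyridine, pyridine, THF, 0 °C → rt
Reagents that add atoms: none
Why: Fluoride-mediated cleavage of the primary allylic silyl ether under buffered, non-basic conditions should spare the isobutyrate, the methylene lactone and ring A and so release the C15 hydroxyl of the target.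

**Compound list**

1 | (S)-lactic acid | C[C@H](O)C(=O)O | starting material
2 | (2S,5S)-2-tert-butyl-5-methyl-1,3-dioxolan-4-one | C[C@@H]1O[C@H](C(C)(C)C)OC1=O | intermediate
3 | allyl bromide | C=CCBr | starting material
4 | (2S,5R)-2-tert-butyl-5-methyl-5-(prop-2-en-1-yl)-1,3-dioxolan-4-one | C[C@]1(CC=C)O[C@H](C(C)(C)C)OC1=O | intermediate
5 | (2R)-2-hydroxy-N-methoxy-N,2-dimethylpent-4-enamide | C=CC[C@@](C)(O)C(=O)N(C)OC | intermediate
6 | 2-bromoprop-2-en-1-ol | C=C(Br)CO | starting material
7 | (2-bromoprop-2-en-1-yloxy)(tert-butyl)dimethylsilane | C=C(Br)CO[Si](C)(C)C(C)(C)C | intermediate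
8 | ethynyltrimethylsilane | C#C[Si](C)(C)C | starting material
9 | tert-butyldimethyl[2-methylidene-4-(trimethylsilyl)but-3-yn-1-yloxy]silane | C=C(CO[Si](C)(C)C(C)(C)C)C#C[Si](C)(C)C | intermediate
10 | tert-butyldimethyl(2-methylidenebut-3-yn-1-yloxy)silane | C=C(CO[Si](C)(C)C(C)(C)C)C#C | intermediate
11 | (4R)-8-[(tert-butyldimethylsilyloxy)methyl]-4-hydroxy-4-methylnona-1,8-dien-6-yn-5-one | C=CC[C@@](C)(O)C(=O)C#CC(=C)CO[Si](C)(C)C(C)(C)C | intermediate
12 | (2R)-5-[3-(tert-butyldimethylsilyloxy)prop-1-en-2-yl]-2-methyl-2-(prop-2-en-1-yl)furan-3(2H)-one | C=CC[C@@]1(C)OC(=CC1=O)C(=C)CO[Si](C)(C)C(C)(C)C | intermediate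
13 | (E)-but-2-enal (crotonaldehyde) | C/C=C/C=O | starting material
14 | (2E)-4-{(2R)-5-[3-(tert-butyldimethylsilyloxy)prop-1-en-2-yl]-2-methyl-3-oxo-2,3-dihydrofuran-2-yl}but-2-enal | O=C/C=C/C[C@@]1(C)OC(=CC1=O)C(=C)CO[Si](C)(C)C(C)(C)C | intermediate
15 | (2R)-5-[3-(tert-butyldimethylsilyloxy)prop-1-en-2-yl]-2-[(2E,4R)-4-hydroxyhexa-2,5-dien-1-yl]-2-methylfuran-3(2H)-one | C=C[C@@H](O)/C=C/C[C@@]1(C)OC(=CC1=O)C(=C)CO[Si](C)(C)C(C)(C)C | intermediate
16 | (2R)-5-[3-(tert-butyldimethylsilyloxy)prop-1-en-2-yl]-2-({(2R,3R)-3-[(1R)-1-hydroxyprop-2-en-1-yl]oxiran-2-yl}methyl)-2-methylfuran-3(2H)-one | C=C[C@@H](O)[C@H]1O[C@@H]1C[C@@]2(C)OC(=CC2=O)C(=C)CO[Si](C)(C)C(C)(C)C | intermediate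
17 | (diethoxyphosphoryl)acetic acid | CCOP(=O)(CC(=O)O)OCC | starting material
18 | (1R)-1-[(2S,3R)-3-({(2R)-5-[3-(tert-butyldimethylsilyloxy)prop-1-en-2-yl]-2-methyl-3-oxo-2,3-dihydrofuran-2-yl}methyl)oxiran-2-yl]prop-2-en-1-yl (diethoxyphosphoryl)acetate | CCOP(=O)(OCC)CC(=O)O[C@H](C=C)[C@H]1O[C@@H]1C[C@@]2(C)OC(=CC2=O)C(=C)CO[Si](C)(C)C(C)(C)C | intermediate
19 | (4Z,6R,7S,8R,10R)-15-(tert-butyldimethylsilyloxy)-3,10:7,8-diepoxy-1-oxo-11,12,13-trinorgermacra-2,4-dien-6-yl (diethoxyphosphoryl)acetate | CCOP(=O)(OCC)CC(=O)O[C@@H]1/C=C(/CO[Si](C)(C)C(C)(C)C)C2=CC(=O)[C@@](C)(C[C@H]3O[C@@H]31)O2 | intermediate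
20 | (4Z,6R,7R,8R,10R)-11-(diethoxyphosphoryl)-15-(tert-butyldimethylsilyloxy)-3,10-epoxy-8-hydroxy-1-oxo-13-norgermacra-2,4-dien-12,6-olide (lithium enolate in the flask, C11 not defined) | CCOP(=O)(OCC)C1C(=O)O[C@@H]2/C=C(/CO[Si](C)(C)C(C)(C)C)C3=CC(=O)[C@@](C)(C[C@@H](O)[C@@H]12)O3 | intermediate
21 | (4Z,6R,7R,8R,10R)-15-(tert-butyldimethylsilyloxy)-3,10-epoxy-8-hydroxy-1-oxogermacra-2,4,11(13)-trien-12,6-olide | C=C1C(=O)O[C@@H]2/C=C(/CO[Si](C)(C)C(C)(C)C)C3=CC(=O)[C@@](C)(C[C@@H](O)[C@@H]12)O3 | intermediate
22 | (4Z,6R,7R,8R,10R)-15-(tert-butyldimethylsilyloxy)-3,10-epoxy-8-(2-methylpropanoyloxy)-1-oxogermacra-2,4,11(13)-trien-12,6-olide | C=C1C(=O)O[C@@H]2/C=C(/CO[Si](C)(C)C(C)(C)C)C3=CC(=O)[C@@](C)(C[C@@H](OC(=O)C(C)C)[C@@H]12)O3 | intermediate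
23 | (4Z,6R,7R,8R,10R)-3,10-epoxy-15-hydroxy-8-(2-methylpropanoyloxy)-1-oxogermacra-2,4,11(13)-trien-12,6-olide (CNP0176924.3) | C=C1C(=O)O[C@@H]2/C=C(/CO)C3=CC(=O)[C@@](C)(C[C@@H](OC(=O)C(C)C)[C@@H]12)O3 | target

**Count and risks**

Total steps: 16. Longest linear sequence: 13 steps (steps 1–3 and 7–16, from 1 to 23; the enyne branch, steps 4–6 and 7–16, is equally long).

Steps most likely to fail:

1. Step 13 (ring-closing metathesis). Ring B has to accommodate a trans epoxide, a ring-cis trisubstituted alkene and the sp2 carbon C3, so closure onto the hindered C4 alkene may be slower than intermolecular metathesis at the C5 vinyl group, leading to oligomers. Fallback: the order of ring closures is changed, setting out from 18. Treatment of open-chain 18 with LiN(SiMe3)2/LiClO4 and then paraformaldehyde (the chemistry of step 14, now free of transannular strain) should give the open-chain methylene lactone alcohol F1. Acylation with isobutyric anhydride and DMAP should give its C8 isobutyrate F2. Ring-closing metathesis of F2 (second-generation Grubbs catalyst, toluene, 80–110 °C), in which the trans-fused lactone instead of the epoxide spans C6–C8, should then give 22, where the route is rejoined.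

2. Step 14 (epoxide opening and methylenation). The five-membered closure contains the enolate carbon and its carbonyl, which is stereoelectronically tight. Within ring B the bulky phosphoryl carbanion may therefore fail to reach the rear of C7, may attack C8 instead, or the freed C8 alkoxide may take over the lactone during the olefination. Fallback: a smaller carbanion and a different methylenation are used, setting out from 16. Acetoacetylation with 2,2,6-trimethyl-4H-1,3-dioxin-4-one (toluene, 110 °C) should give the open-chain epoxy acetoacetate F3, and ring-closing metathesis as in step 13 the macrocyclic epoxy acetoacetate F4. LiN(SiMe3)2/LiClO4 should then close ring C by the classical alkylation of an epoxide with an acetoacetate anion to give the acetyl lactone F5 as its enolate. Paraformaldehyde added to this enolate should bring about deacylative methylenation (aldol addition, acetyl transfer to the new alkoxide, loss of acetate) to give 21, where the route is rejoined.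

3. Step 10 (ligand-controlled vinyl addition). Uncatalysed background addition or competing coordination of the zinc reagent by ring A may erode the facial selectivity at C6. Fallback: catalyst control is replaced by a kinetic resolution, setting out from 14. Addition of CH2=CHMgBr (THF, −78 °C) should give 15 together with its (6S) epimer F6. Submitting the mixture to the conditions of step 11 with a deficit of tBuOOH should epoxidise only the (6R) isomer at C7=C8, giving 16, where the route is rejoined, while F6 is separated.

Further compounds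

F1 | step 13 | open-chain (6R,7R,8R,10R) methylene lactone alcohol (ring C closed, ring B open, C8 hydroxyl free) | C=C[C@H]1OC(=O)C(=C)[C@@H]1[C@H](O)C[C@@]2(C)OC(=CC2=O)C(=C)CO[Si](C)(C)C(C)(C)C
F2 | step 13 | C8 isobutyrate of F1 | C=C[C@H]1OC(=O)C(=C)[C@@H]1[C@H](OC(=O)C(C)C)C[C@@]2(C)OC(=CC2=O)C(=C)CO[Si](C)(C)C(C)(C)C
F3 | step 14 | open-chain (6R,7S,8R,10R) epoxy acetoacetate (3-oxobutanoate of 16) | CC(=O)CC(=O)O[C@H](C=C)[C@H]1O[C@@H]1C[C@@]2(C)OC(=CC2=O)C(=C)CO[Si](C)(C)C(C)(C)C
F4 | step 14 | macrocyclic (4Z,6R,7S,8R,10R) epoxy acetoacetate (3-oxobutanoate analogue of 19) | CC(=O)CC(=O)O[C@@H]1/C=C(/CO[Si](C)(C)C(C)(C)C)C2=CC(=O)[C@@](C)(C[C@H]3O[C@@H]31)O2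
F5 | step 14 | (4Z,6R,7R,8R,10R) 11-acetyl lactone with free C8 hydroxyl (acetyl analogue of 20) | CC(=O)C1C(=O)O[C@@H]2/C=C(/CO[Si](C)(C)C(C)(C)C)C3=CC(=O)[C@@](C)(C[C@@H](O)[C@@H]12)O3
F6 | step 10 | (6S) epimer of 15 | C=C[C@H](O)/C=C/C[C@@]1(C)OC(=CC1=O)C(=C)CO[Si](C)(C)C(C)(C)C
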